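**Strategy.** The target is two (+)-catechin units joined C6′ (upper ring B) to C8 (lower ring A). In the lower unit the pyran ether bond O1–C8a and the biaryl bond at C8 sit on adjacent carbons of ring A, which is the imprint of an aryne. The key step therefore takes an open-chain (1R,2S)-2-benzyloxy-1,3-diarylpropan-1-ol bearing F at C8a and Br at C8, generates the C8–C8a aryne, lets the C2 alkoxide close ring C by O1–C8a bond formation, and couples the resulting C8 aryl-metal in the same flask with a 6′-iodide made from (+)-catechin. Global hydrogenolysis then frees the ten phenols and alcohols.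

Key step: step 10

Remark: the C8–C6′ biaryl axis carries no descriptor in the target; it is taken as not configurationally defined and no atroposelective step is planned. Flavan numbering (O1, C2, C3, C4, C4a, C5–C8, C8a; ring B primed) is used for both halves, also in the open-chain precursors.

**Step 1**
Reactants: 1 (+)-catechin
Product: 2 (2R,3S)-5,7-bis(benzyloxy)-2-[3,4-bis(benzyloxy)phenyl]chroman-3-ol
Conditions: BnBr (4.4 equiv), K2CO3, DMF, 0 °C → rt
Reagents that add atoms: benzyl bromide, BrCc1ccccc1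
Why: Williamson ether synthesis in which carbonate deprotonates only the four phenols, so the secondary 3-OH stays free and no stereocenter is touched.

**Step 2**
Reactants: 2 (2R,3S)-5,7-bis(benzyloxy)-2-[3,4-bis(benzyloxy)phenyl]chroman-3-ol
Product: 3 (2R,3S)-3,5,7-tris(benzyloxy)-2-[3,4-bis(benzyloxy)phenyl]chromane
Conditions: NaH, BnBr, DMF, 0 °C → rt
Reagents that add atoms: benzyl bromide, BrCc1ccccc1
Why: Williamson etherification of the sodium 3-alkoxide caps the only oxygen of the upper half that could later act as a competing internal nucleophile, without affecting C2 or C3.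

**Step 3**
Reactants: 3 (2R,3S)-3,5,7-tris(benzyloxy)-2-[3,4-bis(benzyloxy)phenyl]chromane
Product: 5 (2R,3S)-3,5,7-tris(benzyloxy)-2-[4,5-bis(benzyloxy)-2-iodophenyl]-6,8-dibromochromane, via dibromide 4 (not isolated)
Conditions: NBS (2.1 equiv), CH2Cl2, −20 → 0 °C; then NIS (1.2 equiv), CF3CO2H (cat.), MeCN, rt
Reagents that add atoms: N-bromosuccinimide, O=C1CCC(=O)N1Br; N-iodosuccinimide, O=C1CCC(=O)N1I
Why: Electrophilic aromatic halogenation in which the phloroglucinol-type ring A takes both bromines (C8, then C6) and is thereby blocked, so that acid-activated NIS iodinates ring B at C6′, para to the 3′-benzyloxy group and ortho to the alkyl substituent.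

**Step 4**
Reactants: 6 1,3,5-trifluorobenzene
Product: 7 1,3-bis(benzyloxy)-5-fluorobenzene
Conditions: BnOH (2.2 equiv), NaH (2.2 equiv), THF/N-methylpyrrolidone, 0 → 80 °C
Reagents that add atoms: benzyl alcohol, OCc1ccccc1
Why: Twofold nucleophilic aromatic substitution by sodium benzyloxide, each alkoxy group slowing the next substitution so that the third fluorine should be retained.

**Step 5**
Reactants: 7 1,3-bis(benzyloxy)-5-fluorobenzene
Product: 9 1,5-bis(benzyloxy)-2-bromo-3-fluoro-4-iodobenzene, via monobromide 8 (not isolated)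
Conditions: NBS (1.0 equiv), MeCN, 0 °C; then NIS (1.1 equiv), CF3CO2H (cat.), rt
Reagents that add atoms: N-bromosuccinimide, O=C1CCC(=O)N1Br; N-iodosuccinimide, O=C1CCC(=O)N1I
Why: Sequential electrophilic aromatic halogenation at the two equivalent positions ortho to fluorine, each ortho and para to a benzyloxy group, the position between the two benzyloxy groups being the most hindered.

**Step 6**
Reactants: 9 1,5-bis(benzyloxy)-2-bromo-3-fluoro-4-iodobenzene; 10 methyl (2S)-oxirane-2-carboxylate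
Product: 12 methyl (2S)-3-[4,6-bis(benzyloxy)-3-bromo-2-fluorophenyl]-2-hydroxypropanoate, via arylmagnesium chloride 11 (not isolated)
Conditions: i-PrMgCl·LiCl (1.05 equiv), THF, −40 °C; then CuI (10 mol %), 10, −40 → −10 °C; aq. NH4Cl
Reagents that add atoms: none
Why: Iodine–magnesium exchange takes place at C–I in preference to C–Br, and copper-catalysed epoxide opening by the aryl Grignard at the unsubstituted carbon leaves the glycidate stereocenter, which becomes C3 (S), untouched.

**Step 7**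
Reactants: 12 methyl (2S)-3-[4,6-bis(benzyloxy)-3-bromo-2-fluorophenyl]-2-hydroxypropanoate
Product: 13 methyl (2S)-2-(benzyloxy)-3-[4,6-bis(benzyloxy)-3-bromo-2-fluorophenyl]propanoate
Conditions: BnBr, Ag2O, CH2Cl2, 4 Å sieves, rt, dark
Reagents that add atoms: benzyl bromide, BrCc1ccccc1
Why: Silver-oxide-mediated Williamson-type O-benzylation proceeds without a strong base, so the α-hydroxy ester should not enolise and the C3 configuration is kept.

**Step 8**
Reactants: 13 methyl (2S)-2-(benzyloxy)-3-[4,6-bis(benzyloxy)-3-bromo-2-fluorophenyl]propanoate; 14 1,2-bis(benzyloxy)-4-bromobenzene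
Product: 17 (2S)-2-(benzyloxy)-1-[3,4-bis(benzyloxy)phenyl]-3-[4,6-bis(benzyloxy)-3-bromo-2-fluorophenyl]propan-1-one, via Weinreb amide 15 (not isolated), via arylmagnesium bromide 16 (not isolated)
Conditions: MeNH(OMe)·HCl (1.5 equiv), i-PrMgCl (3.0 equiv), THF, −20 °C; then 16 (from 14, Mg, THF), −20 → 0 °C; aq. NH4Cl
Reagents that add atoms: none
Why: One-flask Weinreb ketone synthesis in which magnesium-amide aminolysis of the ester gives the N-methoxy-N-methylamide, whose chelated tetrahedral adduct with the aryl Grignard collapses to the ketone only on work-up, with no enolisation of the α-center at low temperature.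

**Step 9**
Reactants: 17 (2S)-2-(benzyloxy)-1-[3,4-bis(benzyloxy)phenyl]-3-[4,6-bis(benzyloxy)-3-bromo-2-fluorophenyl]propan-1-one
Product: 18 (1R,2S)-2-(benzyloxy)-1-[3,4-bis(benzyloxy)phenyl]-3-[4,6-bis(benzyloxy)-3-bromo-2-fluorophenyl]propan-1-ol
Conditions: Zn(BH4)2, Et2O, −20 → 0 °C
Reagents that add atoms: none
Why: Chelation-controlled hydride reduction (Cram chelate model) in which zinc bridges the carbonyl and α-benzyloxy oxygens and hydride enters from the face of the α-hydrogen, which should give the anti (1R,2S) alcohol that maps onto the 2,3-trans flavan.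

**Step 10**
Reactants: 18 (1R,2S)-2-(benzyloxy)-1-[3,4-bis(benzyloxy)phenyl]-3-[4,6-bis(benzyloxy)-3-bromo-2-fluorophenyl]propan-1-ol; 5 (2R,3S)-3,5,7-tris(benzyloxy)-2-[4,5-bis(benzyloxy)-2-iodophenyl]-6,8-dibromochromane
Product: 23 (2R,3S)-3,5,7-tris(benzyloxy)-2-[3,4-bis(benzyloxy)phenyl]-8-{4,5-bis(benzyloxy)-2-[(2R,3S)-3,5,7-tris(benzyloxy)-6,8-dibromochroman-2-yl]phenyl}chromane, via dilithio species 19 (not isolated), via aryne alkoxide 20 (not isolated), via 8-lithioflavan 21 (not isolated), via arylzinc chloride 22 (not isolated)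
Conditions: t-BuLi (3.0 equiv), THF (0.02 M), −78 °C, then warm to −20 °C; ZnCl2 (1.3 equiv), −20 °C → rt; 5 (1.1 equiv), Pd2(dba)3 (2.5 mol %), SPhos (10 mol %), 60 °C
Reagents that add atoms: none
Why: t-BuLi deprotonates the C2 hydroxyl and exchanges the C8 bromine for lithium to give 19, which on warming loses LiF across C8–C8a; the aryne 20 is captured in the ring plane at C8a by the tethered C2 lithium alkoxide, which forms the O1–C8a bond and leaves an aryllithium at C8 (21) that is transmetalated to zinc (22) and joined to C6′ of iodide 5 by Negishi coupling. The closest known reaction types are the ring closure of arynes by tethered alkoxide or amide nucleophiles with further use of the aryl-metal so formed, and the Negishi coupling of di-ortho-substituted arylzinc halides with hindered biarylphosphine ligands. Ring C closes in a 6-exo-dig sense, the attacked aryne carbon C8a lying inside the new ring and C8 outside it. No stereocenter is created: C2 and C3 keep the (2R,3S) configuration set in steps 6 and 9 because neither of their C–O bonds is broken, and the biaryl axis is not controlled. The step needs attack at C8a and not at C8, which the three-atom tether and the inductive stabilisation of charge at C8 by the C7 benzyloxy group secure; it needs the C2 oxygen as the only internal nucleophile, which the benzyl cap on the C3 oxygen secures by excluding a five-membered closure; and it needs coupling at C–I and not at the two C–Br bonds of 5, which the faster oxidative addition of the iodide to zerovalent palladium secures. High dilution should keep intermolecular capture of the aryne in the background.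

**Step 11**
Reactants: 23 (2R,3S)-3,5,7-tris(benzyloxy)-2-[3,4-bis(benzyloxy)phenyl]-8-{4,5-bis(benzyloxy)-2-[(2R,3S)-3,5,7-tris(benzyloxy)-6,8-dibromochroman-2-yl]phenyl}chromane
Product: 24 (2R,3S)-2-(3,4-dihydroxyphenyl)-8-{4,5-dihydroxy-2-[(2R,3S)-3,5,7-trihydroxychroman-2-yl]phenyl}chromane-3,5,7-triol
Conditions: H2 (1 atm), Pd(OH)2/C, Et3N (2.2 equiv), THF–MeOH, rt
Reagents that add atoms: none
Why: Catalytic hydrogenolysis should cleave the ten benzyl ethers and, with the amine as HBr acceptor, the two aryl C–Br bonds that served as blocking groups on the upper ring A, without touching any stereocenter.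

**Compound list**

1 | (+)-catechin, (2R,3S)-2-(3,4-dihydroxyphenyl)chromane-3,5,7-triol | Oc1cc(O)c2c(c1)O[C@H](c1ccc(O)c(O)c1)[C@@H](O)C2 | starting material
2 | (2R,3S)-5,7-bis(benzyloxy)-2-[3,4-bis(benzyloxy)phenyl]chroman-3-ol (5,7,3′,4′-tetra-O-benzylcatechin) | c1ccccc1COc1cc(OCc2ccccc2)c2c(c1)O[C@H](c1ccc(OCc3ccccc3)c(OCc3ccccc3)c1)[C@@H](O)C2 | intermediate
3 | (2R,3S)-3,5,7-tris(benzyloxy)-2-[3,4-bis(benzyloxy)phenyl]chromane (penta-O-benzylcatechin) | c1ccccc1COc1cc(OCc2ccccc2)c2c(c1)O[C@H](c1ccc(OCc3ccccc3)c(OCc3ccccc3)c1)[C@@H](OCc1ccccc1)C2 | intermediate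
4 | (2R,3S)-3,5,7-tris(benzyloxy)-2-[3,4-bis(benzyloxy)phenyl]-6,8-dibromochromane | c1ccccc1COc1c(Br)c(OCc2ccccc2)c2c(c1Br)O[C@H](c1ccc(OCc3ccccc3)c(OCc3ccccc3)c1)[C@@H](OCc1ccccc1)C2 | intermediate (not isolated)
5 | (2R,3S)-3,5,7-tris(benzyloxy)-2-[4,5-bis(benzyloxy)-2-iodophenyl]-6,8-dibromochromane (6,8-dibromo-6′-iodo derivative of 3) | c1ccccc1COc1c(Br)c(OCc2ccccc2)c2c(c1Br)O[C@H](c1cc(OCc3ccccc3)c(OCc3ccccc3)cc1I)[C@@H](OCc1ccccc1)C2 | intermediate
6 | 1,3,5-trifluorobenzene | Fc1cc(F)cc(F)c1 | starting material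
7 | 1,3-bis(benzyloxy)-5-fluorobenzene | Fc1cc(OCc2ccccc2)cc(OCc2ccccc2)c1 | intermediate
8 | 1,5-bis(benzyloxy)-2-bromo-3-fluorobenzene | Fc1cc(OCc2ccccc2)cc(OCc2ccccc2)c1Br | intermediate (not isolated)
9 | 1,5-bis(benzyloxy)-2-bromo-3-fluoro-4-iodobenzene | Fc1c(I)c(OCc2ccccc2)cc(OCc2ccccc2)c1Br | intermediate
10 | methyl (2S)-oxirane-2-carboxylate (methyl (S)-glycidate) | COC(=O)[C@@H]1CO1 | starting material
11 | [4,6-bis(benzyloxy)-3-bromo-2-fluorophenyl]magnesium chloride | Cl[Mg]c1c(F)c(Br)c(OCc2ccccc2)cc1OCc1ccccc1 | intermediate (not isolated)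
12 | methyl (2S)-3-[4,6-bis(benzyloxy)-3-bromo-2-fluorophenyl]-2-hydroxypropanoate | COC(=O)[C@@H](O)Cc1c(F)c(Br)c(OCc2ccccc2)cc1OCc1ccccc1 | intermediate
13 | methyl (2S)-2-(benzyloxy)-3-[4,6-bis(benzyloxy)-3-bromo-2-fluorophenyl]propanoate | COC(=O)[C@@H](OCc1ccccc1)Cc1c(F)c(Br)c(OCc2ccccc2)cc1OCc1ccccc1 | intermediate
14 | 1,2-bis(benzyloxy)-4-bromobenzene | Brc1ccc(OCc2ccccc2)c(OCc2ccccc2)c1 | starting material
15 | (2S)-2-(benzyloxy)-3-[4,6-bis(benzyloxy)-3-bromo-2-fluorophenyl]-N-methoxy-N-methylpropanamide | CON(C)C(=O)[C@@H](OCc1ccccc1)Cc1c(F)c(Br)c(OCc2ccccc2)cc1OCc1ccccc1 | intermediate (not isolated)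
16 | [3,4-bis(benzyloxy)phenyl]magnesium bromide | Br[Mg]c1ccc(OCc2ccccc2)c(OCc2ccccc2)c1 | intermediate (not isolated)
17 | (2S)-2-(benzyloxy)-1-[3,4-bis(benzyloxy)phenyl]-3-[4,6-bis(benzyloxy)-3-bromo-2-fluorophenyl]propan-1-one | O=C(c1ccc(OCc2ccccc2)c(OCc2ccccc2)c1)[C@@H](OCc1ccccc1)Cc1c(F)c(Br)c(OCc2ccccc2)cc1OCc1ccccc1 | intermediate
18 | (1R,2S)-2-(benzyloxy)-1-[3,4-bis(benzyloxy)phenyl]-3-[4,6-bis(benzyloxy)-3-bromo-2-fluorophenyl]propan-1-ol | O[C@H](c1ccc(OCc2ccccc2)c(OCc2ccccc2)c1)[C@@H](OCc1ccccc1)Cc1c(F)c(Br)c(OCc2ccccc2)cc1OCc1ccccc1 | intermediate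
19 | lithium alkoxide of 18 with lithium in place of bromine at C8 | [Li]O[C@H](c1ccc(OCc2ccccc2)c(OCc2ccccc2)c1)[C@@H](OCc1ccccc1)Cc1c(F)c([Li])c(OCc2ccccc2)cc1OCc1ccccc1 | intermediate (not isolated)
20 | C8–C8a aryne carrying the C2 lithium alkoxide | [Li]O[C@H](c1ccc(OCc2ccccc2)c(OCc2ccccc2)c1)[C@@H](OCc1ccccc1)CC1=C(OCc2ccccc2)C=C(OCc2ccccc2)C#C1 | intermediate (not isolated)
21 | (2R,3S)-3,5,7-tris(benzyloxy)-2-[3,4-bis(benzyloxy)phenyl]chroman-8-yllithium | c1ccccc1COc1cc(OCc2ccccc2)c2c(c1[Li])O[C@H](c1ccc(OCc3ccccc3)c(OCc3ccccc3)c1)[C@@H](OCc1ccccc1)C2 | intermediate (not isolated)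
22 | (2R,3S)-3,5,7-tris(benzyloxy)-2-[3,4-bis(benzyloxy)phenyl]chroman-8-ylzinc chloride | c1ccccc1COc1cc(OCc2ccccc2)c2c(c1[Zn]Cl)O[C@H](c1ccc(OCc3ccccc3)c(OCc3ccccc3)c1)[C@@H](OCc1ccccc1)C2 | intermediate (not isolated)
23 | (2R,3S)-3,5,7-tris(benzyloxy)-2-[3,4-bis(benzyloxy)phenyl]-8-{4,5-bis(benzyloxy)-2-[(2R,3S)-3,5,7-tris(benzyloxy)-6,8-dibromochroman-2-yl]phenyl}chromane | c1ccccc1COc1c(Br)c(OCc2ccccc2)c2c(c1Br)O[C@H](c1cc(OCc3ccccc3)c(OCc3ccccc3)cc1-c1c(OCc4ccccc4)cc(OCc4ccccc4)c3c1O[C@H](c1ccc(OCc4ccccc4)c(OCc4ccccc4)c1)[C@@H](OCc1ccccc1)C3)[C@@H](OCc1ccccc1)C2 | intermediate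
24 | (2R,3S)-2-(3,4-dihydroxyphenyl)-8-{4,5-dihydroxy-2-[(2R,3S)-3,5,7-trihydroxychroman-2-yl]phenyl}chromane-3,5,7-triol | Oc1cc(O)c2c(c1)O[C@H](c1cc(O)c(O)cc1-c1c(O)cc(O)c3c1O[C@H](c1ccc(O)c(O)c1)[C@@H](O)C3)[C@@H](O)C2 | target

**Step count and risks**

Total step count: 11. Longest linear sequence: 8 steps (steps 4 to 11); steps 1 to 3 form the convergent branch that joins in step 10.

Steps most likely to fail:

1. Step 10 (key step). Intermolecular capture of the aryne by aryllithium species could give oligomers. Proton transfer from benzylic ether CH2 groups to the aryllithiums is possible. The hindered Negishi coupling could stall or stray into the C–Br bonds. Fallback: the two bond formations are separated and ring C is closed by nucleophilic aromatic substitution instead of through the aryne. From 18, t-BuLi at −78 °C followed at once by ZnCl2 at −78 °C gives an ortho-fluoro arylzinc that keeps its fluoride. Negishi coupling of it with 5 (Pd2(dba)3, SPhos) should give the open-chain biaryl fluoro alcohol F1. Its potassium alkoxide (KN(SiMe3)2, 18-crown-6, THF/DMF, 60–80 °C) should then displace the C8a fluoride, which is meta to both benzyloxy groups, in a 6-exo closure that comes back to the route at 23.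

2. Step 6. The hindered aryl Grignard could add to the ester carbonyl instead of opening the epoxide. The epoxide could be opened by chloride. MgClF could be lost before the coupling. Fallback: an epoxide without a carbonyl group is used and the ketone is built afterwards. From 11, copper-catalysed opening of (S)-glycidyl trityl ether should give the trityl-protected secondary alcohol F2. Benzylation (NaH, BnBr) gives the benzyl ether F3, and detritylation (TsOH, MeOH/CH2Cl2) gives the primary alcohol F4. Dess–Martin oxidation gives the aldehyde F5. Addition of 16 gives the carbinol F6 as a mixture of C1 epimers, and a second Dess–Martin oxidation comes back to the route at ketone 17.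

3. Step 5. Two successive halogenations in one flask could under- or over-halogenate and scramble halogens, giving dibromo, bromo-iodo and diiodo arenes that are hard to separate. Fallback: 7 is dibrominated symmetrically (NBS, 2.1 equiv) to the dibromide F7. A single bromine–magnesium exchange (i-PrMgCl·LiCl, THF, 0 °C) then desymmetrises it and should give the same arylmagnesium chloride, coming back to the route at 11.

**Further compounds**

F1 | step 10 | (1R,2S)-2-(benzyloxy)-1-[3,4-bis(benzyloxy)phenyl]-3-{4,6-bis(benzyloxy)-3-[4,5-bis(benzyloxy)-2-((2R,3S)-3,5,7-tris(benzyloxy)-6,8-dibromochroman-2-yl)phenyl]-2-fluorophenyl}propan-1-ol | c1ccccc1COc1c(Br)c(OCc2ccccc2)c2c(c1Br)O[C@H](c1cc(OCc3ccccc3)c(OCc3ccccc3)cc1-c1c(F)c(C[C@H](OCc3ccccc3)[C@H](O)c3ccc(OCc4ccccc4)c(OCc4ccccc4)c3)c(OCc3ccccc3)cc1OCc1ccccc1)[C@@H](OCc1ccccc1)C2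
F2 | step 6 | (2S)-1-[4,6-bis(benzyloxy)-3-bromo-2-fluorophenyl]-3-(trityloxy)propan-2-ol | C(c1ccccc1)(c1ccccc1)(c1ccccc1)OC[C@@H](O)Cc1c(F)c(Br)c(OCc2ccccc2)cc1OCc1ccccc1
F3 | step 6 | (2S)-2-(benzyloxy)-1-[4,6-bis(benzyloxy)-3-bromo-2-fluorophenyl]-3-(trityloxy)propane | C(c1ccccc1)(c1ccccc1)(c1ccccc1)OC[C@@H](OCc1ccccc1)Cc1c(F)c(Br)c(OCc2ccccc2)cc1OCc1ccccc1
F4 | step 6 | (2S)-2-(benzyloxy)-3-[4,6-bis(benzyloxy)-3-bromo-2-fluorophenyl]propan-1-ol | OC[C@@H](OCc1ccccc1)Cc1c(F)c(Br)c(OCc2ccccc2)cc1OCc1ccccc1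
F5 | step 6 | (2S)-2-(benzyloxy)-3-[4,6-bis(benzyloxy)-3-bromo-2-fluorophenyl]propanal | O=C[C@@H](OCc1ccccc1)Cc1c(F)c(Br)c(OCc2ccccc2)cc1OCc1ccccc1
F6 | step 6 | (2S)-2-(benzyloxy)-1-[3,4-bis(benzyloxy)phenyl]-3-[4,6-bis(benzyloxy)-3-bromo-2-fluorophenyl]propan-1-ol as a mixture of C1 epimers | OC(c1ccc(OCc2ccccc2)c(OCc2ccccc2)c1)[C@@H](OCc1ccccc1)Cc1c(F)c(Br)c(OCc2ccccc2)cc1OCc1ccccc1
F7 | step 5 | 1,5-bis(benzyloxy)-2,4-dibromo-3-fluorobenzene | Fc1c(Br)c(OCc2ccccc2)cc(OCc2ccccc2)c1Br
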